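The numbers in the tables are simulated with made-up constants, and the scatter is random.

- The percentage point was my unit: a reading scatters by 1 percentage point, and flasks within 1.5 points count as equal.

| flask | G | D | J | Q | temperature | remark | time |
|---|---|---|---|---|---|---|---|
| gamma | 0.48 M | 0.48 M | 0.48 M | 3.4 mM | 20 °C | run made earlier |  |
| alpha | 0.48 M | 0.48 M | 0.48 M | 5.3 mM | 38 °C | run made earlier |  |
| eta | 0.48 M | 0.48 M | 0.24 M | 2.4 mM | 20 °C | run made earlier |  |
| oak | 0.48 M | 0.48 M | 0.480 M | 2.4 mM | 50 °C |  | 8.0 d |
| ash | 0.48 M | 0.48 M | 0.480 M | 2.4 mM | 25 °C |  | 8.0 d |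
| maple | 0.48 M | 0.48 M | 0.480 M | 2.4 mM |  | at 25 °C until 40 h, from then on at 50 °C | 8.0 d |

| run | time / d | Ul / % | Yx / % |
|---|---|---|---|
| gamma | 8.00 | 25.2 | 0 |
| gamma | 12.0 | 27.1 | 2.8 |
| gamma | 20.0 | 27.0 | 0.1 |
| gamma | 25.0 | 26.5 | 2.5 |
| alpha | 0.833 | 18.6 | 0.7 |
| alpha | 2.50 | 20.6 | 0.9 |
| alpha | 5.00 | 20.0 | 1.6 |
| alpha | 10.0 | 21.0 | 0 |
| eta | 4.00 | 12.2 | 0.9 |
| eta | 12.0 | 14.0 | 0.1 |
| eta | 20.0 | 15.6 | 0 |
| eta | 25.0 | 14.3 | 0.9 |

(readings scatter by 1 percentage point)

- Q is single-handed; G and D are mirror images of each other, charged as a racemate, each of them at the stated concentration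
- the analysis behind the earlier runs scatters by 1 percentage point, standard deviation
- steps that have been proposed: J -> X; J + Q + G -> Q + Ul; 2 Q -> E; 2 J -> Z; J + Q + D -> Q + Yx
- an excess is the difference of the two amounts in percent of their sum
- an excess is below zero if the other one leads

- the best flask by excess of Ul over Yx; "all alike" if 1.5 percentage points covers them all (oak / ash / maple / all alike)
- excess of Ul over Yx at the end, oak
- excess of Ul over Yx at the end, ash
- excess of Ul over Yx at the end, maple

- I followed one molecule of J through Q to its fork between G and D. The proposed steps to X, Z and E favour neither side, so I looked at that fork and at how far each run got.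
- The mean readings of the three runs gave 30.1 for the fork ratio, the factor by which a G molecule is likelier than a D molecule to be taken at equal concentration. This selectivity factor is the logarithm of the G left over that of the D left, each as a fraction of its own charge.
- This reading was loose: Yx averaged 0.875%, with a standard error of about a third of that.
- I then turned the question round and asked what would part the flasks. With the ratio held, Ul at eta's mean 14.0% gave an excess of 92.5%, and Ul at gamma's mean 26.4% gave 91.1%. That gap of 1.4 points lies inside the margin.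
- Yx per Ul read 0.0434, so I estimated that, at equal Ul, one flask would stand apart from another if that ratio shifted by about 18.8%. Assuming that the ratio stayed inside that band, I committed to oak, ash and maple lying within the margin of one another.
- The forecast said all alike, with 92% for oak, 91.5% for ash and 92% for maple: “All three land near 92%”.
- The flasks gave 90.2% in oak, 91.2% in ash and 91.3% in maple, hence all alike.

    J → X (k = 0.00932 h⁻¹, Ea = 112 kJ mol⁻¹)
    J + Q + G → Q + Ul (k = 42.8 L² mol⁻² h⁻¹, Ea = 49.0 kJ mol⁻¹)
    2 Q → E (k = 20.3 L mol⁻¹ h⁻¹, Ea = 58.0 kJ mol⁻¹)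
    2 J → Z (k = 0.0135 L mol⁻¹ h⁻¹, Ea = 77.0 kJ mol⁻¹)
    J + Q + D → Q + Yx (k = 1.53 L² mol⁻² h⁻¹, Ea = 57.0 kJ mol⁻¹)
    (constants at 25 °C)

- In oak at 0.0670 d, the half-life of D by its step was 13 d against 0.60 d for G, a ratio of 21.7; the end contents put the fork ratio at 21.8 in oak and 28.0 in ash, yet with oak's Ul at half of ash's, their excesses stood 1.00 point apart. The neighbour of oak charged with 1.9 M of J, holding Ul 27.6% and Yx 1.81%, kept a fork ratio of 21.8 and fell to 87.7%, which is 3.5 points below ash.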